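The substrate in these flasks reacts with partner after a small charge of initiator starts the reaction. Target appears and disappears on the way, and the question is how much substrate has reacted by 3.0 d.

in all of them: substrate 0.051 M; initiator 2.5 mM
- violet: partner 0.042 M; run made earlier
- red: partner 0.16 M; run made earlier
- south-west: partner 0.0560 M; time 3.0 d
- south: partner 0.110 M; time 3.0 d
- north: partner 0.220 M; time 3.0 d

| run | time / h | substrate / % | target / % |
|---|---|---|---|
| violet | 3.00 | 87.8 | 6.4 |
| violet | 10.0 | 69.5 | 9.7 |
| violet | 15.0 | 59.4 | 9.8 |
| violet | 25.0 | 47.2 | 6.7 |
| violet | 40.0 | 33.7 | 4.4 |
| red | 3.00 | 70.4 | 15.6 |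
| red | 5.00 | 57.8 | 21.5 |
| red | 10.0 | 37.4 | 22.7 |
| red | 20.0 | 17.0 | 14.7 |
| red | 40.0 | 4.9 | 4.6 |

(scatter of a reading: 0.5 percentage points)

- what has gone from substrate into another species counts as reacted, even if it can come back

- part of the substrate that has reacted at the end, south-west
- part of the substrate that has reacted at the end, south
- part of the substrate that has reacted at the end, north
- what raising the concentration of partner from its lowest to its highest value here does to the part of the substrate that has reacted (changes below 5 percentage points count as none) (it falls / it rises / no change)

I plotted ln(charge of substrate / substrate left) against time. In the violet run it started with a slope, a local pseudo-first-order constant, of 0.0434 h⁻¹, and between its last two readings the slope was 0.0225 h⁻¹. The logarithm of early over late slope, divided by the time between the middles of those two intervals, I call the fade: 0.0212 h⁻¹. The red run, at higher c(partner), started steeper, at 0.117 h⁻¹, yet read a fade of 0.0222 h⁻¹. So I took partner to stretch the curve and leave its bending alone.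

At the last readings the curves stood at 1.09 in violet and 3.02 in red, which makes the stretch go as c(partner) to the power 0.763. I reckoned violet's slope at 0.0192 h⁻¹ at its last reading and let it go on fading, which put its curve at 1.53 at 3.0 d and gave a reckoned level of 1.99. Stretched by 1.25 for south-west, that gives 85.2% reacted and a level of 91.7%. South gives 95.9% and north 99.6%.

The forecast said 83%, 95% and 99%, and on raising c(partner) said of the reacted part: it rises. It read the bending its own way: “This suggests the initiator is dying”. On south-west I stood 2.2 percentage points above it.

The simulation gave 88.4%, 97.8% and 99.1%, and on raising c(partner) it said of the reacted part: it rises, by 11 points.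

    initiator → 2 initiating radical (k = 0.0308 h⁻¹)
    substrate + initiating radical → capped initiator + first chain carrier (k = 8.98 × 10⁶ M⁻¹ h⁻¹)
    partner + first chain carrier ⇌ target + second chain carrier (K = 0.501, k = 1.11 × 10⁶ M⁻¹ h⁻¹)
    substrate + second chain carrier → released group + first chain carrier (k = 1.58 × 10⁶ M⁻¹ h⁻¹)
    2 first chain carrier → ended chains A (k = 2.10 × 10⁷ M⁻¹ s⁻¹)
    2 second chain carrier → ended chains B (k = 3.30 × 10⁶ M⁻¹ s⁻¹)
    substrate + released group ⇌ idle adduct, settled at all times (K = 17.0 M⁻¹)
    target → over-reaction product (k = 0.152 h⁻¹)

The difference in c(partner) is the main reason for the rise: north, with that difference taken away, gives 88.4% instead of 99.1%. In south-west the wearing away of initiator is a part of what held the flask short: with it taken away, 100% reacts instead of 88.4%. By the fade, I reckoned the slope in south-west at 0.217 of its start at 3.0 d, and the flask had 11% of its initiator left then.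

Read later, at 8.0 d, the same south-west charge should by the fade stand at 91.2%. The simulation gave 96.3%, with 0.27% of the initiator left.

The data come from a simulation for substances that don't exist.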